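**Retrosynthetic overview** (chain locants C1–C23 run from the ethyl end of ring A; C3–C7 are the ring A carbons, C15–C19 the ring B carbons)
1. Target ⇐ C9-hydroxyl-directed 1,3-anti reduction of the C11 ketone of a (12E)-enone ⇐ loss of a C13 acetate from a β-acetoxy ketone.
2. Key disconnection C11–C12: visible-light nickel acyl–alkyl coupling of a ring A S-2-pyridyl thioester (C1–C11) with a ring B secondary chloride (C12–C23).
3. Both halves ⇐ one symmetrical pyranone by vinylogous aldol additions at its ethyl groups: to an (S)-Roche-ester aldehyde (C8–C10), to (S)-2-chloropropanal (C20, C21; chlorine then removed) and to (R)-2-chloropropanal (C14; C12 and C13 later become the alkene).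
4. Rings: the pyranone ring is made once (step 1) and serves as ring A and as ring B; no ring is formed afterwards.

Assumption: the symmetrical pyranone is made rather than bought, and lithium dienolates of 2-ethyl-4-pyranones are taken to add to aldehydes with anti simple diastereoselection.

**Step 1**
Reactants: 1 pentan-3-one; 2 propanoic acid
Product: 3 2,6-diethyl-3,5-dimethyl-4H-pyran-4-one
Conditions: 2 (2.5 equiv), polyphosphoric acid, 120–130 °C
Reagents that add atoms: none
Why: Acid-mediated C-acylation of the ketone at both α-carbons followed by cyclodehydration of the 1,3,5-triketone (polyphosphoric acid pyranone synthesis) gives the symmetrical pyranone, and no stereocentre is formed.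

**Step 2**
Reactants: 4 methyl (S)-2-chloropropanoate
Product: 5 (S)-2-chloropropanal
Conditions: i-Bu2AlH (1.05 equiv), Et2O, −78 °C; aq. potassium sodium tartrate; distilled and used at once
Reagents that add atoms: none
Why: Partial ester reduction stops at the aldehyde because the aluminium hemiacetal of an α-chloro ester is stable at −78 °C, and the bought stereocentre is not touched.

**Step 3**
Reactants: 3 2,6-diethyl-3,5-dimethyl-4H-pyran-4-one; 5 (S)-2-chloropropanal
Product: 7 2-[(2S,3R,4S)-4-chloro-3-(triethylsilyloxy)pentan-2-yl]-6-ethyl-3,5-dimethyl-4H-pyran-4-one, via lithium aldolate 6 (not isolated)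
Conditions: LiN(SiMe3)2 (1.05 equiv), THF, −78 °C; 5 (1.4 equiv), −78 °C; then Et3SiOTf (1.6 equiv), −78 → −40 °C
Reagents that add atoms: triethylsilyl trifluoromethanesulfonate, CC[Si](CC)(CC)OS(=O)(=O)C(F)(F)F
Why: Vinylogous aldol addition from the exocyclic carbon of the lithium dienolate, in which the Cornforth (polar Felkin–Anh) model places the new C21–O anti to C22–Cl and the open transition state of the E-configured dienolate places the C20 methyl anti to C21–O, while silylation at −78 °C forestalls epoxide closure.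

**Step 4**
Reactants: 7 2-[(2S,3R,4S)-4-chloro-3-(triethylsilyloxy)pentan-2-yl]-6-ethyl-3,5-dimethyl-4H-pyran-4-one
Product: 8 2-ethyl-3,5-dimethyl-6-[(2S,3S)-3-(triethylsilyloxy)pentan-2-yl]-4H-pyran-4-one
Conditions: (Me3Si)3SiH (1.5 equiv), azobis(isobutyronitrile) (0.2 equiv), PhMe, 85 °C
Reagents that add atoms: none
Why: Radical chain dehalogenation (silyl radical abstracts chlorine, the secondary radical takes hydrogen from the silane) erases the directing C22 stereocentre after it has set C20 and C21, which are not touched.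

**Step 5**
Reactants: 9 methyl (R)-2-chloropropanoate
Product: 10 (R)-2-chloropropanal
Conditions: i-Bu2AlH (1.05 equiv), Et2O, −78 °C; aq. potassium sodium tartrate; distilled and used at once
Reagents that add atoms: none
Why: Partial ester reduction as in step 2, with the bought stereocentre left intact.

**Step 6**
Reactants: 8 2-ethyl-3,5-dimethyl-6-[(2S,3S)-3-(triethylsilyloxy)pentan-2-yl]-4H-pyran-4-one; 10 (R)-2-chloropropanal
Product: 12 (2R,3S,4R)-2-chloro-4-{3,5-dimethyl-4-oxo-6-[(2S,3S)-3-(triethylsilyloxy)pentan-2-yl]-4H-pyran-2-yl}pentan-3-yl acetate, via lithium aldolate 11 (not isolated)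
Conditions: LiN(SiMe3)2 (1.1 equiv), THF, −78 °C; 10 (1.5 equiv), −78 °C; then Ac2O (3 equiv), −78 → −20 °C
Reagents that add atoms: acetic anhydride, CC(=O)OC(C)=O
Why: Kinetic deprotonation takes the unbranched ethyl CH2 rather than the hindered C20–H, the same vinylogous aldol addition sets C13–O anti to C12–Cl (Cornforth) and the C14 methyl anti to C13–O so that the (R)-aldehyde delivers (14R), and acetylation of the aldolate installs the leaving group for step 13.

**Step 7**
Reactants: 13 methyl (S)-3-hydroxy-2-methylpropanoate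
Product: 14 methyl (S)-2-methyl-3-(triethylsilyloxy)propanoate
Conditions: Et3SiCl, imidazole, CH2Cl2, 0 °C
Reagents that add atoms: chlorotriethylsilane, CC[Si](Cl)(CC)CC
Why: Routine silyl ether formation at the primary alcohol, the stereocentre that becomes C10 being bought.

**Step 8**
Reactants: 14 methyl (S)-2-methyl-3-(triethylsilyloxy)propanoate
Product: 15 (S)-2-methyl-3-(triethylsilyloxy)propanal
Conditions: i-Bu2AlH (1.1 equiv), CH2Cl2, −78 °C; aq. potassium sodium tartrate
Reagents that add atoms: none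
Why: Partial ester reduction at −78 °C gives the configurationally stable β-silyloxy aldehyde without epimerisation.

**Step 9**
Reactants: 3 2,6-diethyl-3,5-dimethyl-4H-pyran-4-one; 15 (S)-2-methyl-3-(triethylsilyloxy)propanal
Product: 18 2-[(2R,3R,4S)-3,5-dihydroxy-4-methylpentan-2-yl]-6-ethyl-3,5-dimethyl-4H-pyran-4-one, via lithium aldolate 16 (not isolated), via hydroxy silyl ether 17 (not isolated)
Conditions: LiN(SiMe3)2 (1.05 equiv), THF, −78 °C; 15 (1.1 equiv), −78 °C; then 1 M HCl, THF, 0 → 23 °C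
Reagents that add atoms: none
Why: Vinylogous aldol addition under Felkin–Anh control by the α-methyl stereocentre (C9–OH syn to C10–Me) with the same anti simple diastereoselection (C8–Me anti to C9–OH), after which dilute acid cleaves the primary triethylsilyl ether.

**Step 10**
Reactants: 18 2-[(2R,3R,4S)-3,5-dihydroxy-4-methylpentan-2-yl]-6-ethyl-3,5-dimethyl-4H-pyran-4-one
Product: 19 (2R,3S,4R)-4-(6-ethyl-3,5-dimethyl-4-oxo-4H-pyran-2-yl)-3-hydroxy-2-methylpentanoic acid
Conditions: 2,2,6,6-tetramethylpiperidine-1-oxyl (0.2 equiv), PhI(OAc)2 (2.5 equiv), MeCN/H2O 1:1, 0 → 23 °C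
Reagents that add atoms: water, O
Why: Oxoammonium oxidation is selective for the primary alcohol and runs in water through the aldehyde hydrate to the acid, leaving the secondary C9–OH and the C10 stereocentre alone.

**Step 11**
Reactants: 19 (2R,3S,4R)-4-(6-ethyl-3,5-dimethyl-4-oxo-4H-pyran-2-yl)-3-hydroxy-2-methylpentanoic acid
Product: 20 S-(pyridin-2-yl) (2R,3S,4R)-4-(6-ethyl-3,5-dimethyl-4-oxo-4H-pyran-2-yl)-3-hydroxy-2-methylpentanethioate
Conditions: 2,2′-dipyridyl disulfide (1.3 equiv), PPh3 (1.3 equiv), CH2Cl2, 23 °C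
Reagents that add atoms: 2,2′-dipyridyl disulfide, c1ccc(SSc2ccccn2)nc1
Why: Mukaiyama redox condensation (acyloxyphosphonium trapped by pyridine-2-thiolate) activates the acid under neutral conditions without touching the β-hydroxyl or the α-stereocentre.

**Step 12**
Reactants: 20 S-(pyridin-2-yl) thioester of the C1–C11 acid; 12 C12 chloride with C13 acetate (C12–C23 half)
Product: 21 C11 ketone of the full C1–C23 chain (13-acetoxy; 9-hydroxy; 21-triethylsilyloxy; both C12 epimers)
Conditions: NiBr2(MeOCH2CH2OMe) (10 mol %), 4,4′-di-tert-butyl-2,2′-bipyridine (12 mol %), [Ir(L)2(dtbbpy)]PF6 (2 mol %; L = cyclometalated 2-(2,4-difluorophenyl)-5-(trifluoromethyl)pyridine, dtbbpy = the same bipyridine), (Me3Si)3SiNH(1-adamantyl) (1.6 equiv), K3PO4 (20 mol %), DMA, 450 nm LEDs, 25 °C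
Reagents that add atoms: none
Why: Proposed new method: a silyl-radical-mediated nickel/photoredox acyl cross-electrophile coupling of an unactivated secondary alkyl chloride with an S-2-pyridyl thioester, in which the photoexcited iridium complex oxidises the aminosilane, the silicon-centred radical formed after aza-Brook shift abstracts chlorine from C12, the C12 radical is captured by the acyl complex of divalent nickel that arises from insertion of zerovalent nickel into the C(acyl)–S bond, reductive elimination from trivalent nickel forms the C11–C12 bond and the reduced photocatalyst returns monovalent nickel to the zerovalent state; the closest known reaction types are the silyl-radical metallaphotoredox cross-electrophile coupling of alkyl chlorides with aryl halides and the nickel-catalysed reductive acylation of alkyl iodides with 2-pyridyl thioesters, and the C12 configuration does not matter because step 13 erases it.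

**Step 13**
Reactants: 21 C11 ketone (13-acetoxy; C12 epimers)
Product: 22 (12E)-enone (9-hydroxy; 11-oxo; 21-triethylsilyloxy)
Conditions: 1,8-diazabicyclo[5.4.0]undec-7-ene (1.5 equiv), CH2Cl2, 0 °C, 20 min
Reagents that add atoms: none
Why: E1cB elimination of acetate through the C12 enolate is regiospecific (only C12–H is both α to the ketone and β to the acetate) and gives the favoured E-enone, so the C12 and C13 stereocentres disappear after having relayed chirality to C14.

**Step 14**
Reactants: 22 (12E)-enone (21-triethylsilyloxy)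
Product: 23 (12E)-9,21-dihydroxy-12-en-11-one
Conditions: HF·pyridine, pyridine, THF, 0 °C
Reagents that add atoms: none
Why: Buffered fluoride desilylation frees C21–OH without acid- or base-induced isomerisation of the enone or of C14.

**Step 15**
Reactants: 23 (12E)-9,21-dihydroxy-12-en-11-one
Product: 24 CNP0408419.9 (8R,9R,10R,11R,12E,14R,20S,21S)
Conditions: Me4NBH(OAc)3 (6 equiv), MeCN/AcOH 1:1, −25 °C
Reagents that add atoms: none
Why: Evans–Saksena reduction, in which the C9 hydroxyl exchanges an acetate on boron and delivers hydride to the enone carbonyl intramolecularly through a chair transition state, gives the 9,11-anti diol and hence (11R) by 1,2-reduction.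

**Compound list**
1 | pentan-3-one | CCC(=O)CC | starting material
2 | propanoic acid | CCC(=O)O | starting material
3 | 2,6-diethyl-3,5-dimethyl-4H-pyran-4-one | CCc1oc(CC)c(C)c(=O)c1C | intermediate
4 | methyl (S)-2-chloropropanoate | C[C@H](Cl)C(=O)OC | starting material
5 | (S)-2-chloropropanal | C[C@H](Cl)C=O | intermediate
6 | lithium (2S,3R,4S)-4-chloro-2-(6-ethyl-3,5-dimethyl-4-oxo-4H-pyran-2-yl)pentan-3-olate | [Li+].CCc1oc([C@@H](C)[C@@H]([O-])[C@@H](Cl)C)c(C)c(=O)c1C | intermediate
7 | 2-[(2S,3R,4S)-4-chloro-3-(triethylsilyloxy)pentan-2-yl]-6-ethyl-3,5-dimethyl-4H-pyran-4-one | CCc1oc([C@@H](C)[C@@H](O[Si](CC)(CC)CC)[C@@H](Cl)C)c(C)c(=O)c1C | intermediate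
8 | 2-ethyl-3,5-dimethyl-6-[(2S,3S)-3-(triethylsilyloxy)pentan-2-yl]-4H-pyran-4-one | CCc1oc([C@@H](C)[C@@H](O[Si](CC)(CC)CC)CC)c(C)c(=O)c1C | intermediate
9 | methyl (R)-2-chloropropanoate | C[C@@H](Cl)C(=O)OC | starting material
10 | (R)-2-chloropropanal | C[C@@H](Cl)C=O | intermediate
11 | lithium (2R,3S,4R)-2-chloro-4-{3,5-dimethyl-4-oxo-6-[(2S,3S)-3-(triethylsilyloxy)pentan-2-yl]-4H-pyran-2-yl}pentan-3-olate | [Li+].C[C@@H](Cl)[C@@H]([O-])[C@@H](C)c1oc([C@@H](C)[C@@H](O[Si](CC)(CC)CC)CC)c(C)c(=O)c1C | intermediate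
12 | (2R,3S,4R)-2-chloro-4-{3,5-dimethyl-4-oxo-6-[(2S,3S)-3-(triethylsilyloxy)pentan-2-yl]-4H-pyran-2-yl}pentan-3-yl acetate | C[C@@H](Cl)[C@@H](OC(C)=O)[C@@H](C)c1oc([C@@H](C)[C@@H](O[Si](CC)(CC)CC)CC)c(C)c(=O)c1C | intermediate
13 | methyl (S)-3-hydroxy-2-methylpropanoate | COC(=O)[C@@H](C)CO | starting material
14 | methyl (S)-2-methyl-3-(triethylsilyloxy)propanoate | COC(=O)[C@@H](C)CO[Si](CC)(CC)CC | intermediate
15 | (S)-2-methyl-3-(triethylsilyloxy)propanal | O=C[C@@H](C)CO[Si](CC)(CC)CC | intermediate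
16 | lithium (2S,3R,4R)-4-(6-ethyl-3,5-dimethyl-4-oxo-4H-pyran-2-yl)-2-methyl-1-(triethylsilyloxy)pentan-3-olate | [Li+].CCc1oc([C@H](C)[C@H]([O-])[C@@H](C)CO[Si](CC)(CC)CC)c(C)c(=O)c1C | intermediate
17 | 2-ethyl-6-[(2R,3R,4S)-3-hydroxy-4-methyl-5-(triethylsilyloxy)pentan-2-yl]-3,5-dimethyl-4H-pyran-4-one | CCc1oc([C@H](C)[C@H](O)[C@@H](C)CO[Si](CC)(CC)CC)c(C)c(=O)c1C | intermediate
18 | 2-[(2R,3R,4S)-3,5-dihydroxy-4-methylpentan-2-yl]-6-ethyl-3,5-dimethyl-4H-pyran-4-one | CCc1oc([C@H](C)[C@H](O)[C@@H](C)CO)c(C)c(=O)c1C | intermediate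
19 | (2R,3S,4R)-4-(6-ethyl-3,5-dimethyl-4-oxo-4H-pyran-2-yl)-3-hydroxy-2-methylpentanoic acid | CCc1oc([C@H](C)[C@H](O)[C@@H](C)C(=O)O)c(C)c(=O)c1C | intermediate
20 | S-(pyridin-2-yl) (2R,3S,4R)-4-(6-ethyl-3,5-dimethyl-4-oxo-4H-pyran-2-yl)-3-hydroxy-2-methylpentanethioate | CCc1oc([C@H](C)[C@H](O)[C@@H](C)C(=O)Sc2ccccn2)c(C)c(=O)c1C | intermediate
21 | (2R,3S,4RS,6R,7S,8R)-2-{3,5-dimethyl-4-oxo-6-[(2S,3S)-3-(triethylsilyloxy)pentan-2-yl]-4H-pyran-2-yl}-8-(6-ethyl-3,5-dimethyl-4-oxo-4H-pyran-2-yl)-7-hydroxy-4,6-dimethyl-5-oxononan-3-yl acetate (C11 ketone, C12 epimers) | CCc1oc([C@H](C)[C@H](O)[C@@H](C)C(=O)C(C)[C@@H](OC(C)=O)[C@@H](C)c2oc([C@@H](C)[C@@H](O[Si](CC)(CC)CC)CC)c(C)c(=O)c2C)c(C)c(=O)c1C | intermediate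
22 | 2-[(2R,3E,6R,7S,8R)-8-(6-ethyl-3,5-dimethyl-4-oxo-4H-pyran-2-yl)-7-hydroxy-4,6-dimethyl-5-oxonon-3-en-2-yl]-3,5-dimethyl-6-[(2S,3S)-3-(triethylsilyloxy)pentan-2-yl]-4H-pyran-4-one | CCc1oc([C@H](C)[C@H](O)[C@@H](C)C(=O)/C(C)=C/[C@@H](C)c2oc([C@@H](C)[C@@H](O[Si](CC)(CC)CC)CC)c(C)c(=O)c2C)c(C)c(=O)c1C | intermediate
23 | 2-[(2R,3E,6R,7S,8R)-8-(6-ethyl-3,5-dimethyl-4-oxo-4H-pyran-2-yl)-7-hydroxy-4,6-dimethyl-5-oxonon-3-en-2-yl]-6-[(2S,3S)-3-hydroxypentan-2-yl]-3,5-dimethyl-4H-pyran-4-one | CCc1oc([C@H](C)[C@H](O)[C@@H](C)C(=O)/C(C)=C/[C@@H](C)c2oc([C@@H](C)[C@@H](O)CC)c(C)c(=O)c2C)c(C)c(=O)c1C | intermediate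
24 | CNP0408419.9: 2-[(2R,3E,5R,6R,7R,8R)-8-(6-ethyl-3,5-dimethyl-4-oxo-4H-pyran-2-yl)-5,7-dihydroxy-4,6-dimethylnon-3-en-2-yl]-6-[(2S,3S)-3-hydroxypentan-2-yl]-3,5-dimethyl-4H-pyran-4-one | CCc1oc([C@H](C)[C@H](O)[C@@H](C)[C@@H](O)/C(C)=C/[C@@H](C)c2oc([C@@H](C)[C@@H](O)CC)c(C)c(=O)c2C)c(C)c(=O)c1C | target

**Step count and risks**
Total step count: 15. Longest linear sequence: 9 steps (13 → 24 through steps 7 to 15).

Three steps most likely to fail:

Step 12 (the proposed coupling). The risks are slow chlorine abstraction at the hindered secondary C–Cl, attack of silyl radicals on the thioester, and loss of the β-acetate from an alkyl–nickel intermediate. The fallback uses known chemistry, sets out from 8 (and uses 20) and comes back at 21. Methyl (R)-2-bromopropanoate F1 is reduced with i-Bu2AlH at −78 °C to (R)-2-bromopropanal F2. Addition of this aldehyde to the lithium dienolate of 8 (LiN(SiMe3)2, THF, −78 °C, AcOH quench at −78 °C) gives the bromohydrin 2-[(2R,3S,4R)-4-bromo-3-hydroxypentan-2-yl]-3,5-dimethyl-6-[(2S,3S)-3-(triethylsilyloxy)pentan-2-yl]-4H-pyran-4-one F3. Acetylation (Ac2O, pyridine, 4-(dimethylamino)pyridine) gives the bromo acetate (2R,3S,4R)-2-bromo-4-{3,5-dimethyl-4-oxo-6-[(2S,3S)-3-(triethylsilyloxy)pentan-2-yl]-4H-pyran-2-yl}pentan-3-yl acetate F4. The bromo acetate and 20 are then joined by the established thermal nickel-catalysed reductive acylation of alkyl halides with S-2-pyridyl thioesters (NiCl2(MeOCH2CH2OMe), 4,4′-di-tert-butyl-2,2′-bipyridine, Zn powder, NaI, DMA, 25 °C), which gives 21; the route continues with step 13.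

Step 6. The risks are competing deprotonation at C20–H, enolisation or racemisation of the α-chloro aldehyde by the basic dienolate, and modest simple diastereoselection. The fallback avoids strong base, sets out from 8 and comes back at 12. Soft enolisation of 8 (t-BuMe2SiOTf, Et3N, CH2Cl2, −78 → 0 °C; silyloxypyrylium formation, then deprotonation of the less hindered ethyl group) gives the silyl trienol ether (2Z)-4-(tert-butyldimethylsilyloxy)-2-ethylidene-3,5-dimethyl-6-[(2S,3S)-3-(triethylsilyloxy)pentan-2-yl]-2H-pyran F5. A BF3·OEt2-promoted vinylogous Mukaiyama aldol addition of this ether to 10 (CH2Cl2, −78 °C, open transition state, Cornforth sense unchanged) and aqueous work-up give the chlorohydrin 2-[(2R,3S,4R)-4-chloro-3-hydroxypentan-2-yl]-3,5-dimethyl-6-[(2S,3S)-3-(triethylsilyloxy)pentan-2-yl]-4H-pyran-4-one F6. Ac2O, pyridine and 4-(dimethylamino)pyridine convert it into 12.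

Step 3. The risk is the anti simple diastereoselection of the pyranone dienolate, on which C20 and C21 depend; the same premise underlies step 9. The fallback makes the C20–C21 pair by enolate alkylation and ring B by condensation, sets out from pentan-3-one 1 and comes back at 8. Methyl (S)-3-hydroxypentanoate F7 is methylated anti to its hydroxyl by Fráter–Seebach alkylation of the dianion (LiN(i-Pr)2 2.2 equiv, MeI, THF, −78 → −20 °C) to methyl (2S,3S)-3-hydroxy-2-methylpentanoate F8. Silylation (Et3SiCl, imidazole) gives methyl (2S,3S)-2-methyl-3-(triethylsilyloxy)pentanoate F9. Ketone 1 is acylated with ethyl propanoate (NaH, Et2O) to 4-methylheptane-3,5-dione F10. The dianion of this diketone (NaH, then n-BuLi, THF, 0 °C) undergoes Claisen condensation with the silylated ester to give the triketone (8S,9S)-4,6,8-trimethyl-9-(triethylsilyloxy)undecane-3,5,7-trione F11. Cyclodehydration (PPh3, CCl4, THF, 23 °C) closes ring B and gives 8.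

**Further compounds**
F1 | step 12 | methyl (R)-2-bromopropanoate | C[C@@H](Br)C(=O)OC
F2 | step 12 | (R)-2-bromopropanal | C[C@@H](Br)C=O
F3 | step 12 | 2-[(2R,3S,4R)-4-bromo-3-hydroxypentan-2-yl]-3,5-dimethyl-6-[(2S,3S)-3-(triethylsilyloxy)pentan-2-yl]-4H-pyran-4-one | C[C@@H](Br)[C@@H](O)[C@@H](C)c1oc([C@@H](C)[C@@H](O[Si](CC)(CC)CC)CC)c(C)c(=O)c1C
F4 | step 12 | (2R,3S,4R)-2-bromo-4-{3,5-dimethyl-4-oxo-6-[(2S,3S)-3-(triethylsilyloxy)pentan-2-yl]-4H-pyran-2-yl}pentan-3-yl acetate | C[C@@H](Br)[C@@H](OC(C)=O)[C@@H](C)c1oc([C@@H](C)[C@@H](O[Si](CC)(CC)CC)CC)c(C)c(=O)c1C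
F5 | step 6 | (2Z)-4-(tert-butyldimethylsilyloxy)-2-ethylidene-3,5-dimethyl-6-[(2S,3S)-3-(triethylsilyloxy)pentan-2-yl]-2H-pyran | C/C=C1\OC([C@@H](C)[C@@H](O[Si](CC)(CC)CC)CC)=C(C)C(O[Si](C)(C)C(C)(C)C)=C1C
F6 | step 6 | 2-[(2R,3S,4R)-4-chloro-3-hydroxypentan-2-yl]-3,5-dimethyl-6-[(2S,3S)-3-(triethylsilyloxy)pentan-2-yl]-4H-pyran-4-one | C[C@@H](Cl)[C@@H](O)[C@@H](C)c1oc([C@@H](C)[C@@H](O[Si](CC)(CC)CC)CC)c(C)c(=O)c1C
F7 | step 3 | methyl (S)-3-hydroxypentanoate | CC[C@H](O)CC(=O)OC
F8 | step 3 | methyl (2S,3S)-3-hydroxy-2-methylpentanoate | COC(=O)[C@@H](C)[C@@H](O)CC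
F9 | step 3 | methyl (2S,3S)-2-methyl-3-(triethylsilyloxy)pentanoate | COC(=O)[C@@H](C)[C@@H](O[Si](CC)(CC)CC)CC
F10 | step 3 | 4-methylheptane-3,5-dione | CCC(=O)C(C)C(=O)CC
F11 | step 3 | (8S,9S)-4,6,8-trimethyl-9-(triethylsilyloxy)undecane-3,5,7-trione | CCC(=O)C(C)C(=O)C(C)C(=O)[C@@H](C)[C@@H](O[Si](CC)(CC)CC)CC
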